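**Grey first.** The grey run climbed early and then flattened, with 0.134 M of target at 1.6 h and 0.169 M at 3.5 h, so one constant read from its start did not fit its end. I wanted one hand number joining the two.

| flask | substrate | free catalyst | target | time |
|---|---|---|---|---|
| grey | 0.600 M | 0.00300 M |  |  |
| blue | 0.360 M | 0.00300 M |  |  |
| ochre | 0.300 M | 0.00300 M |  |  |
| red | 0.600 M | 0.00300 M | 0.300 M |  |
| violet | 0.600 M | 0.00900 M |  | 3.5 h |

| run | time / h | [target] / M |
|---|---|---|
| grey run | 0.14 | 0.020 |
| grey run | 0.31 | 0.036 |
| grey run | 0.70 | 0.075 |
| grey run | 1.6 | 0.134 |
| grey run | 3.5 | 0.169 |
| blue run | 0.14 | 0.010 |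
| blue run | 0.31 | 0.025 |
| blue run | 0.70 | 0.045 |
| blue run | 1.6 | 0.084 |
| blue run | 3.5 | 0.104 |
| ochre run | 0.14 | 0.008 |
| ochre run | 0.31 | 0.021 |
| ochre run | 0.70 | 0.043 |
| ochre run | 1.6 | 0.067 |
| ochre run | 3.5 | 0.083 |
| red run | 0.14 | 0.317 |
| red run | 0.31 | 0.335 |
| red run | 0.70 | 0.362 |
| red run | 1.6 | 0.363 |
| red run | 3.5 | 0.362 |

(readings scatter by 0.005 M)

- Overall: substrate -> target, with free catalyst as catalyst.
- Constant volume, constant temperature.
- An order is taken over about fifteen percent of the charge, up and down.

- reaction order in [substrate] at the outset, round the charge of the grey run, defined at two percent of the substrate turned into target (one fixed amount of target, the same in the runs compared)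
- target in the violet run at 3.5 h, as a share of the substrate charged

**Mean activity.** The grey reading at 0.31 h gave me an early pseudo-first-order constant of 0.200 h⁻¹, a reading with its scatter. At 3.5 h the log conversion, ln of charge over charge less target, stood at 0.331. I replaced the falling curve by its mean and kept 0.474 as the mean activity, the log conversion over early constant times time. It is read from target, so any loss of target counts in it.

**Substrate charge.** By hand, a first-order flask with the same catalyst reaches the same share at a given time whatever its charge. At 3.5 h, grey, blue and ochre reached 28.2 %, 28.9 % and 27.7 %. From ochre to grey, target at 3.5 h rose with the charge to the power 1.03, a late reading with its scatter over a wider span than the asked order, and I took it as my rough estimate of that order.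

**Charged target.** By hand, target that slowed the start would show at the first reading. The red run gained 0.0170 M there against 0.020 M in grey, then read 0.362 M at 0.70 h and 0.362 M at 3.5 h.

**Catalyst charge.** No earlier run turned this setting. Violet carries 3.00 times the catalyst of grey, so I scaled its early constant by that factor, assuming first order in free catalyst. With the mean activity held, I reckoned 62.9 % at 3.5 h. A catalyst whose loss quickens with its own amount would lower that figure.

**The forecast.** The forecast gave an order of 0.93 (0.75 to 1.1) and 44 % (37 % to 58 %) for violet, below my figure, with the remark “This is an extrapolation, since catalyst loading was never varied.”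

**The result.** The simulation gave an order of 1.1 round the grey charge and 41.8 % of the charge as target in violet at 3.5 h.

    free catalyst + substrate → target + free catalyst (81.72 L mol⁻¹ h⁻¹)
    target → decomposed product (0.1307 h⁻¹)
    2 free catalyst → 2 spent catalyst (90.72 L mol⁻¹ h⁻¹)

**Paired death.** Violet's mean activity came to 0.259, lower than grey's 0.474, and the passing of free catalyst in pairs into spent catalyst held violet's target down. The first half-life of free catalyst by this step alone is 0.612 h in violet, shorter than 1.84 h in grey. Violet without that step reached 67.7 % instead of 41.8 %, and its mean activity of 0.539 is twice the violet value.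

The earlier runs and the new flask are simulated for an exercise, noise included.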